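**Retrosynthetic overview**

1. Target ⇐ selective 4‑methoxybenzoylation of the secondary allylic alcohol ⇐ hydroxyl‑directed 1,2‑reduction of a cis‑fused β‑hydroxy hydroazulenone.
2. Hydroazulenone ⇐ one semipinacol 1,2‑shift in a trans‑fused decalin‑4a,8a‑diol (O‑4a silylated, exocyclic methylene at C1): the ring‑fusion bond C8a–C4a moves from C8a to C1. Ring A (C1–C4, C4a, C8a) contracts to the cyclopentane, ring B (C4a, C5–C8, C8a) grows to the cycloheptenone, and C8a becomes the ketone.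
3. Enabling feature: in the trans‑decalin the C8a–OH is axial on ring A, so the only C–C bond on C8a that can overlap with a cation at C1 is C8a–C4a. Alkenyl C8 is equatorial, and C4a carries its oxygen axial, which leads to the cis ring fusion with OH and CH3 cis.
4. Decalin diol ⇐ singlet‑oxygen ene reaction of a bicyclic 1,3‑diene (oxygen anti to OSiEt3) ⇐ ring‑closing metathesis (ring B) ⇐ Grignard addition anti to isopropyl ⇐ Stille vinylation ⇐ α‑iodination of (R)‑piperitone (ring A, source of chirality).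
5. Ring order: ring A from the terpene, ring B by metathesis, then the five‑ and seven‑membered rings together in the key step.

Key step: step 7

Assumption: (R)‑(−)‑piperitone is taken as commercial material of high enantiomeric purity and is the only source of chirality; decalins are numbered as naphthalenes and hydroazulenes as azulenes.

**Route**

Step 1
Reactants: 1 (R)‑(−)‑piperitone, (6R)‑3‑methyl‑6‑(propan‑2‑yl)cyclohex‑2‑en‑1‑one; 2 iodine
Product: 3 (6R)‑2‑iodo‑3‑methyl‑6‑(propan‑2‑yl)cyclohex‑2‑en‑1‑one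
Conditions: I2, pyridine/CH2Cl2 (1:1), DMAP (0.2 equiv), rt, dark
Reagents that add atoms: iodine, II
Why: α‑Iodination of a cyclic enone by amine conjugate addition, iodination of the enolate and elimination; no stereocentre is formed and the weak base should not enolise C6.

Step 2
Reactants: 3 (6R)‑2‑iodo‑3‑methyl‑6‑(propan‑2‑yl)cyclohex‑2‑en‑1‑one; 4 tributyl(ethenyl)stannane
Product: 5 (6R)‑2‑ethenyl‑3‑methyl‑6‑(propan‑2‑yl)cyclohex‑2‑en‑1‑one
Conditions: PdCl2(PhCN)2 (5 mol %), AsPh3 (10 mol %), CuI (10 mol %), N‑methylpyrrolidone, rt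
Reagents that add atoms: tributyl(ethenyl)stannane, C=C[Sn](CCCC)(CCCC)CCCC
Why: Stille coupling of an α‑iodoenone under neutral conditions puts the future C8 of ring B on the enone α‑carbon without touching the base‑labile C6 centre.

Step 3
Reactants: 5 (6R)‑2‑ethenyl‑3‑methyl‑6‑(propan‑2‑yl)cyclohex‑2‑en‑1‑one; 6 4‑bromo‑2‑methylbut‑1‑ene
Product: 8 (1S,6R)‑2‑ethenyl‑3‑methyl‑1‑(3‑methylbut‑3‑en‑1‑yl)‑6‑(propan‑2‑yl)cyclohex‑2‑en‑1‑ol, via Grignard reagent 7 (not isolated)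
Conditions: 6, Mg, THF, rt → 40 °C; then 5, LaCl3·2LiCl (1 equiv), THF, 0 °C; H2O
Reagents that add atoms: (3‑methylbut‑3‑en‑1‑yl)magnesium bromide (7, from 6 and Mg), C=C(C)CC[Mg]Br
Why: Lanthanide‑promoted Grignard 1,2‑addition to a hindered, enolisable ketone whose β‑carbon is fully substituted; the nucleophile should enter anti to the adjacent isopropyl group, which sets C1 with OH cis to isopropyl, as in additions to menthone‑type ketones.

Step 4
Reactants: 8 (1S,6R)‑2‑ethenyl‑3‑methyl‑1‑(3‑methylbut‑3‑en‑1‑yl)‑6‑(propan‑2‑yl)cyclohex‑2‑en‑1‑ol; 9 triethylsilyl trifluoromethanesulfonate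
Product: 10 triethyl{[(1S,6R)‑2‑ethenyl‑3‑methyl‑1‑(3‑methylbut‑3‑en‑1‑yl)‑6‑(propan‑2‑yl)cyclohex‑2‑en‑1‑yl]oxy}silane
Conditions: Et3SiOTf, 2,6‑lutidine, CH2Cl2, −78 → 0 °C
Reagents that add atoms: triethylsilyl trifluoromethanesulfonate, CC[Si](CC)(CC)OS(=O)(=O)C(F)(F)F
Why: Silyl triflate silylation of a tertiary alcohol; the bulky OSiEt3 later shields one face of the diene in step 6 and removes O‑4a as an electron donor in step 7.

Step 5
Reactants: 10 triethyl{[(1S,6R)‑2‑ethenyl‑3‑methyl‑1‑(3‑methylbut‑3‑en‑1‑yl)‑6‑(propan‑2‑yl)cyclohex‑2‑en‑1‑yl]oxy}silane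
Product: 11 triethyl{[(4R,4aS)‑1,7‑dimethyl‑4‑(propan‑2‑yl)‑3,4,5,6‑tetrahydronaphthalen‑4a(2H)‑yl]oxy}silane
Conditions: second‑generation Grubbs catalyst RuCl2(=CHPh)(H2IMes)(PCy3) (5 mol %), toluene, 80 °C
Reagents that add atoms: none
Why: Ring‑closing metathesis between the vinyl group and the 1,1‑disubstituted alkene closes six‑membered ring B with a trisubstituted alkene; the tetrasubstituted ring alkene is inert to the catalyst and no stereocentre changes.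

Step 6
Reactants: 11 triethyl{[(4R,4aS)‑1,7‑dimethyl‑4‑(propan‑2‑yl)‑3,4,5,6‑tetrahydronaphthalen‑4a(2H)‑yl]oxy}silane; 12 dioxygen
Product: 14 (4R,4aS,8aS)‑7‑methyl‑1‑methylidene‑4‑(propan‑2‑yl)‑4a‑[(triethylsilyl)oxy]‑1,2,3,4,4a,5,6,8a‑octahydronaphthalen‑8a‑ol, via allylic hydroperoxide 13 (not isolated)
Conditions: O2, tetraphenylporphyrin (1 mol %), white LED, CH2Cl2, −30 °C; then PPh3, −30 °C → rt
Reagents that add atoms: dioxygen, O=O
Why: Schenck ene reaction of singlet oxygen with the tetrasubstituted alkene of the transoid diene: only C1 carries allylic hydrogens, so oxygen must bond to C8a with hydrogen taken from the methyl group, and attack anti to the pseudoaxial OSiEt3 on C4a should set C8a with its oxygen trans to O‑4a; PPh3 reduces the hydroperoxide.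

Step 7
Reactants: 14 (4R,4aS,8aS)‑7‑methyl‑1‑methylidene‑4‑(propan‑2‑yl)‑4a‑[(triethylsilyl)oxy]‑1,2,3,4,4a,5,6,8a‑octahydronaphthalen‑8a‑ol
Product: 15 (1R,3aS,8aS)‑3a,6‑dimethyl‑1‑(propan‑2‑yl)‑8a‑[(triethylsilyl)oxy]‑2,3,3a,7,8,8a‑hexahydroazulen‑4(1H)‑one
Conditions: N,N′‑bis(3,5‑di‑tert‑butylsalicylidene)‑1,2‑cyclohexanediaminocobalt, Co(C36H52N2O2), divalent cobalt (5 mol %), N‑fluoro‑2,4,6‑trimethylpyridinium tetrafluoroborate (1.5 equiv), PhSiH3 (1.2 equiv), acetone, 0 °C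
Reagents that add atoms: none
Why: A cobalt hydride, formed from the divalent cobalt complex, the N‑fluoropyridinium oxidant and PhSiH3, should transfer a hydrogen atom to the exocyclic CH2 of 14, and the tertiary C1 radical is oxidised by trivalent cobalt to the C1 cation, which turns the methylene into the angular methyl group. Because the C8a–OH is axial on ring A of the trans‑decalin, the ring‑fusion bond C8a–C4a is the only C–C bond on C8a that overlaps with the empty orbital at C1 (alkenyl C8 is equatorial, near the nodal plane), so C4a shifts from C8a to C1 and C8a becomes the carbonyl carbon. No ring is closed by a cyclisation: this single 1,2‑shift of the shared bond contracts ring A to the cyclopentane and expands ring B to the cycloheptenone. The new quaternary centre C3a is set by the suprafacial shift, in which C4a migrates with retention; since O‑4a is axial and C5 equatorial, the product should be cis‑fused with CH3 and OSiEt3 cis, and the isopropyl centre is untouched. The closest known reaction type is the hydrogen‑atom‑transfer‑initiated radical‑polar crossover semipinacol rearrangement of tertiary allylic alcohols, together with the cationic six‑six to five‑seven shift of decalins. The step needs hydrogen‑atom transfer to the exocyclic rather than the ring alkene (secured by the preference of the cobalt hydride for 1,1‑disubstituted alkenes) and C–C shift rather than oxirane closure or fragmentation (secured by the free 8a‑OH as the only donor, O‑4a being silylated).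

Step 8
Reactants: 15 (1R,3aS,8aS)‑3a,6‑dimethyl‑1‑(propan‑2‑yl)‑8a‑[(triethylsilyl)oxy]‑2,3,3a,7,8,8a‑hexahydroazulen‑4(1H)‑one
Product: 16 (1R,3aS,8aS)‑8a‑hydroxy‑3a,6‑dimethyl‑1‑(propan‑2‑yl)‑2,3,3a,7,8,8a‑hexahydroazulen‑4(1H)‑one
Conditions: HF·pyridine, pyridine, THF, 0 °C → rt
Reagents that add atoms: none
Why: Fluoride cleavage of the tertiary silyl ether under buffered, non‑basic conditions, chosen to avoid retro‑aldol opening of the β‑hydroxy ketone.

Step 9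
Reactants: 16 (1R,3aS,8aS)‑8a‑hydroxy‑3a,6‑dimethyl‑1‑(propan‑2‑yl)‑2,3,3a,7,8,8a‑hexahydroazulen‑4(1H)‑one
Product: 17 (1R,3aR,4R,8aS)‑3a,6‑dimethyl‑1‑(propan‑2‑yl)‑1,2,3,3a,4,7,8,8a‑octahydroazulene‑4,8a‑diol
Conditions: Me4NBH(OAc)3, MeCN/AcOH (1:1), −20 °C → rt
Reagents that add atoms: none
Why: Evans–Saksena hydroxyl‑directed reduction: the tertiary 8a‑OH binds boron and delivers hydride to the carbonyl face syn to it, which should give the 1,3‑anti diol (C4 R) by 1,2‑reduction of the enone.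

Step 10
Reactants: 17 (1R,3aR,4R,8aS)‑3a,6‑dimethyl‑1‑(propan‑2‑yl)‑1,2,3,3a,4,7,8,8a‑octahydroazulene‑4,8a‑diol; 18 4‑methoxybenzoyl chloride
Product: 19 (1R,3aR,4R,8aS)‑8a‑hydroxy‑3a,6‑dimethyl‑1‑(propan‑2‑yl)‑1,2,3,3a,4,7,8,8a‑octahydroazulen‑4‑yl 4‑methoxybenzoate
Conditions: pyridine, DMAP (0.2 equiv), CH2Cl2, 0 °C → rt
Reagents that add atoms: 4‑methoxybenzoyl chloride, COc1ccc(C(Cl)=O)cc1
Why: DMAP‑catalysed acylation with an acid chloride is selective for the secondary allylic alcohol over the hindered tertiary 8a‑OH; no stereocentre is affected.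

**Compound list**

1 | (R)‑(−)‑piperitone, (6R)‑3‑methyl‑6‑(propan‑2‑yl)cyclohex‑2‑en‑1‑one | CC1=CC(=O)[C@@H](C(C)C)CC1 | starting material
2 | iodine | II | starting material
3 | (6R)‑2‑iodo‑3‑methyl‑6‑(propan‑2‑yl)cyclohex‑2‑en‑1‑one | CC1=C(I)C(=O)[C@@H](C(C)C)CC1 | intermediate
4 | tributyl(ethenyl)stannane | C=C[Sn](CCCC)(CCCC)CCCC | starting material
5 | (6R)‑2‑ethenyl‑3‑methyl‑6‑(propan‑2‑yl)cyclohex‑2‑en‑1‑one | C=CC1=C(C)CC[C@H](C(C)C)C1=O | intermediate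
6 | 4‑bromo‑2‑methylbut‑1‑ene | C=C(C)CCBr | starting material
7 | (3‑methylbut‑3‑en‑1‑yl)magnesium bromide (not isolated) | C=C(C)CC[Mg]Br | intermediate
8 | (1S,6R)‑2‑ethenyl‑3‑methyl‑1‑(3‑methylbut‑3‑en‑1‑yl)‑6‑(propan‑2‑yl)cyclohex‑2‑en‑1‑ol | C=CC1=C(C)CC[C@H](C(C)C)[C@@]1(O)CCC(C)=C | intermediate
9 | triethylsilyl trifluoromethanesulfonate | CC[Si](CC)(CC)OS(=O)(=O)C(F)(F)F | starting material
10 | triethyl{[(1S,6R)‑2‑ethenyl‑3‑methyl‑1‑(3‑methylbut‑3‑en‑1‑yl)‑6‑(propan‑2‑yl)cyclohex‑2‑en‑1‑yl]oxy}silane | C=CC1=C(C)CC[C@H](C(C)C)[C@@]1(O[Si](CC)(CC)CC)CCC(C)=C | intermediate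
11 | triethyl{[(4R,4aS)‑1,7‑dimethyl‑4‑(propan‑2‑yl)‑3,4,5,6‑tetrahydronaphthalen‑4a(2H)‑yl]oxy}silane | CC1=C2C=C(C)CC[C@]2(O[Si](CC)(CC)CC)[C@@H](C(C)C)CC1 | intermediate
12 | dioxygen | O=O | starting material
13 | (4R,4aS,8aS)‑8a‑hydroperoxy‑7‑methyl‑1‑methylidene‑4‑(propan‑2‑yl)‑4a‑[(triethylsilyl)oxy]‑1,2,3,4,4a,5,6,8a‑octahydronaphthalene (not isolated) | C=C1CC[C@H](C(C)C)[C@@]2(O[Si](CC)(CC)CC)CCC(C)=C[C@]12OO | intermediate
14 | (4R,4aS,8aS)‑7‑methyl‑1‑methylidene‑4‑(propan‑2‑yl)‑4a‑[(triethylsilyl)oxy]‑1,2,3,4,4a,5,6,8a‑octahydronaphthalen‑8a‑ol | C=C1CC[C@H](C(C)C)[C@@]2(O[Si](CC)(CC)CC)CCC(C)=C[C@]12O | intermediate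
15 | (1R,3aS,8aS)‑3a,6‑dimethyl‑1‑(propan‑2‑yl)‑8a‑[(triethylsilyl)oxy]‑2,3,3a,7,8,8a‑hexahydroazulen‑4(1H)‑one | O=C1C=C(C)CC[C@]2(O[Si](CC)(CC)CC)[C@@H](C(C)C)CC[C@]12C | intermediate
16 | (1R,3aS,8aS)‑8a‑hydroxy‑3a,6‑dimethyl‑1‑(propan‑2‑yl)‑2,3,3a,7,8,8a‑hexahydroazulen‑4(1H)‑one | O=C1C=C(C)CC[C@]2(O)[C@@H](C(C)C)CC[C@]12C | intermediate
17 | (1R,3aR,4R,8aS)‑3a,6‑dimethyl‑1‑(propan‑2‑yl)‑1,2,3,3a,4,7,8,8a‑octahydroazulene‑4,8a‑diol | O[C@@H]1C=C(C)CC[C@]2(O)[C@@H](C(C)C)CC[C@]12C | intermediate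
18 | 4‑methoxybenzoyl chloride | COc1ccc(C(Cl)=O)cc1 | starting material
19 | (1R,3aR,4R,8aS)‑8a‑hydroxy‑3a,6‑dimethyl‑1‑(propan‑2‑yl)‑1,2,3,3a,4,7,8,8a‑octahydroazulen‑4‑yl 4‑methoxybenzoate | COc1ccc(C(=O)O[C@@H]2C=C(C)CC[C@]3(O)[C@@H](C(C)C)CC[C@]23C)cc1 | target

Total step count: 10. Longest linear sequence: 10 steps (from 1).

**Steps most likely to fail, with fallbacks**

Step 7. The C1 cation may be captured by the axial 8a‑hydroxyl (oxirane closure) instead of triggering the shift. Hydrogen‑atom transfer may also go to the ring‑B alkene, or the C4a–C8a bond may fragment instead of migrating. The fallback sets out from 1 and Grignard reagent 7 and returns at 15; it contracts the ring before the seven‑membered ring exists. Addition of 7 to 1 (LaCl3·2LiCl, THF, 0 °C) should give (1S,6R)‑3‑methyl‑1‑(3‑methylbut‑3‑en‑1‑yl)‑6‑(propan‑2‑yl)cyclohex‑2‑en‑1‑ol F1. Silylation (Et3SiOTf, 2,6‑lutidine) gives its triethylsilyl ether F2. Epoxidation with m‑CPBA (NaHCO3, CH2Cl2, 0 °C) should take the more electron‑rich ring alkene anti to OSiEt3 and give the epoxy silyl ether F3 (epoxide oxygen trans to OSiEt3, isopropyl cis to OSiEt3). Methylaluminum bis(4‑bromo‑2,6‑di‑tert‑butylphenoxide) (CH2Cl2, −78 °C) then promotes a Meinwald‑type rearrangement of the epoxy silyl ether: the tertiary C–O bond opens and the silyloxy‑bearing ring carbon shifts anti to it. This contracts the cyclohexane to (1S,2S,3R)‑1‑methyl‑2‑(3‑methylbut‑3‑en‑1‑yl)‑3‑(propan‑2‑yl)‑2‑[(triethylsilyl)oxy]cyclopentane‑1‑carbaldehyde F4. Vinylmagnesium bromide gives 1‑[(1R,2S,3R)‑1‑methyl‑2‑(3‑methylbut‑3‑en‑1‑yl)‑3‑(propan‑2‑yl)‑2‑[(triethylsilyl)oxy]cyclopentyl]prop‑2‑en‑1‑ol F5 as both carbinol epimers. Ring‑closing metathesis with the second‑generation Grubbs catalyst gives (1R,3aR,8aS)‑3a,6‑dimethyl‑1‑(propan‑2‑yl)‑8a‑[(triethylsilyl)oxy]‑1,2,3,3a,4,7,8,8a‑octahydroazulen‑4‑ol F6 (both C4 epimers). Dess–Martin oxidation converges both epimers on 15.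

Step 6. Singlet oxygen may attack the wrong face or the ring‑B alkene, hydrogen may be abstracted from C2 instead of the methyl group, or the bis‑allylic hydroperoxide may rearrange before it is reduced. The fallback sets out from 11 and returns at 14. Dimethyldioxirane (acetone, −20 °C) should epoxidise the tetrasubstituted alkene anti to OSiEt3 under neutral conditions to give the vinyl epoxide triethyl{[1,7‑dimethyl‑4‑(propan‑2‑yl)‑1,8a‑epoxy‑1,2,3,4,5,6‑hexahydronaphthalen‑4a‑yl]oxy}silane F7 (epoxide oxygen trans to OSiEt3). Diethylaluminum 2,2,6,6‑tetramethylpiperidide (from Et2AlCl and lithium 2,2,6,6‑tetramethylpiperidide, benzene, 0 °C) then removes a methyl hydrogen syn to the oxirane oxygen and opens the epoxide to the exocyclic allylic alcohol 14.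

Step 9. The hindered tertiary hydroxyl may exchange onto boron too slowly, so that reduction runs undirected with poor facial selectivity or with conjugate reduction. The fallback sets out from 15 and returns at 19; it uses undirected reduction followed by inversion during esterification. Luche reduction of 15 (NaBH4, CeCl3·7H2O, MeOH, −40 °C) should deliver hydride to the face opposite the bulky OSiEt3 and give the epimeric alcohol (1R,3aR,4S,8aS)‑3a,6‑dimethyl‑1‑(propan‑2‑yl)‑8a‑[(triethylsilyl)oxy]‑1,2,3,3a,4,7,8,8a‑octahydroazulen‑4‑ol F8. Mitsunobu esterification with 4‑methoxybenzoic acid (PPh3, diisopropyl azodicarboxylate, toluene) inverts C4 and gives (1R,3aR,4R,8aS)‑3a,6‑dimethyl‑1‑(propan‑2‑yl)‑8a‑[(triethylsilyl)oxy]‑1,2,3,3a,4,7,8,8a‑octahydroazulen‑4‑yl 4‑methoxybenzoate F9. HF·pyridine then frees the tertiary alcohol to give 19.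

Further compounds
F1 | step 7 | (1S,6R)‑3‑methyl‑1‑(3‑methylbut‑3‑en‑1‑yl)‑6‑(propan‑2‑yl)cyclohex‑2‑en‑1‑ol | CC1=C[C@](O)(CCC(C)=C)[C@@H](C(C)C)CC1
F2 | step 7 | triethyl{[(1S,6R)‑3‑methyl‑1‑(3‑methylbut‑3‑en‑1‑yl)‑6‑(propan‑2‑yl)cyclohex‑2‑en‑1‑yl]oxy}silane | CC1=C[C@](O[Si](CC)(CC)CC)(CCC(C)=C)[C@@H](C(C)C)CC1
F3 | step 7 | triethyl{[6‑methyl‑2‑(3‑methylbut‑3‑en‑1‑yl)‑3‑(propan‑2‑yl)‑7‑oxabicyclo[4.1.0]heptan‑2‑yl]oxy}silane, epoxide oxygen trans to OSiEt3, isopropyl cis to OSiEt3 | C[C@]12CC[C@H](C(C)C)[C@@](O[Si](CC)(CC)CC)(CCC(C)=C)[C@H]1O2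
F4 | step 7 | (1S,2S,3R)‑1‑methyl‑2‑(3‑methylbut‑3‑en‑1‑yl)‑3‑(propan‑2‑yl)‑2‑[(triethylsilyl)oxy]cyclopentane‑1‑carbaldehyde | O=C[C@@]1(C)CC[C@H](C(C)C)[C@@]1(O[Si](CC)(CC)CC)CCC(C)=C
F5 | step 7 | 1‑[(1R,2S,3R)‑1‑methyl‑2‑(3‑methylbut‑3‑en‑1‑yl)‑3‑(propan‑2‑yl)‑2‑[(triethylsilyl)oxy]cyclopentyl]prop‑2‑en‑1‑ol, both carbinol epimers | C=CC(O)[C@@]1(C)CC[C@H](C(C)C)[C@@]1(O[Si](CC)(CC)CC)CCC(C)=C
F6 | step 7 | (1R,3aR,8aS)‑3a,6‑dimethyl‑1‑(propan‑2‑yl)‑8a‑[(triethylsilyl)oxy]‑1,2,3,3a,4,7,8,8a‑octahydroazulen‑4‑ol, both C4 epimers | OC1C=C(C)CC[C@]2(O[Si](CC)(CC)CC)[C@@H](C(C)C)CC[C@]12C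
F7 | step 6 | triethyl{[1,7‑dimethyl‑4‑(propan‑2‑yl)‑1,8a‑epoxy‑1,2,3,4,5,6‑hexahydronaphthalen‑4a‑yl]oxy}silane, epoxide oxygen trans to OSiEt3 | C[C@]12CC[C@H](C(C)C)[C@@]3(O[Si](CC)(CC)CC)CCC(C)=C[C@@]31O2
F8 | step 9 | (1R,3aR,4S,8aS)‑3a,6‑dimethyl‑1‑(propan‑2‑yl)‑8a‑[(triethylsilyl)oxy]‑1,2,3,3a,4,7,8,8a‑octahydroazulen‑4‑ol | O[C@H]1C=C(C)CC[C@]2(O[Si](CC)(CC)CC)[C@@H](C(C)C)CC[C@]12C
F9 | step 9 | (1R,3aR,4R,8aS)‑3a,6‑dimethyl‑1‑(propan‑2‑yl)‑8a‑[(triethylsilyl)oxy]‑1,2,3,3a,4,7,8,8a‑octahydroazulen‑4‑yl 4‑methoxybenzoate | COc1ccc(C(=O)O[C@@H]2C=C(C)CC[C@]3(O[Si](CC)(CC)CC)[C@@H](C(C)C)CC[C@]23C)cc1
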